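**Assumptions**
- The target SMILES has no stereodescriptor, stereocentre or fixed axis. The 20-membered ring is treated as conformationally mobile, so the compound is achiral and no enantiocontrol is needed.
- Compounds 4 and 5 are taken to be catalogue chemicals.

**Ring labels:** A is the 1,2,4-trisubstituted phenol ring, B the para-phenylene, C the catechol ring and D the meta-phenylene.

## Retrosynthetic overview
1. The target comes from global O-demethylation and C=C hydrogenation of a 20-membered macrocyclic (Z)-stilbene trimethyl ether.
2. The macrocycle is the only ring formed, since all four arenes are bought. It is closed last by intramolecular McMurry coupling of a B-CHO/C-CHO dialdehyde, which makes the B–C bridge.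
3. The open dialdehyde comes from a Heck coupling of A-ring Br with D-ring vinyl. An aldehyde-sparing hydrogenation then gives the saturated A–D bridge first.
4. The A–O–B ether comes from SNAr of 5-bromo-2-methoxyphenol on 4-fluorobenzaldehyde. The C–O–D ether comes from Chan–Lam coupling of 4-hydroxy-2,3-dimethoxybenzaldehyde with 3-vinylphenylboronic acid.
5. The orthogonal handle pairs (Br/vinyl, then CHO/CHO) fix the head-to-tail regiochemistry without protecting-group or redox-adjustment steps.

## Route

**Step 1**
Reactants: 1, 5-bromo-2-methoxyphenol; 2, 4-fluorobenzaldehyde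
Product: 3, 4-(5-bromo-2-methoxyphenoxy)benzaldehyde (A–O–B ether; Br on A para to OMe, CHO on B para to O)
Conditions: K2CO3, DMF, 120 °C
Reagents that add atoms: none beyond reactant 2 (4-fluorobenzaldehyde, O=Cc1ccc(F)cc1)
Why: In this SNAr (addition–elimination) the para-formyl group activates C–F toward the phenoxide while the unactivated Ar–Br is inert, so both handles survive and no stereocentre is created.

**Step 2**
Reactants: 4, 4-hydroxy-2,3-dimethoxybenzaldehyde; 5, 3-vinylphenylboronic acid
Product: 6, 2,3-dimethoxy-4-(3-vinylphenoxy)benzaldehyde (C–O–D ether)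
Conditions: Cu(OAc)2 (1 equiv), pyridine, 4 Å MS, CH2Cl2, air, rt (2 equiv of 5)
Reagents that add atoms: none beyond reactant 5 (3-vinylphenylboronic acid, C=Cc1cccc(B(O)O)c1)
Why: Chan–Lam–Evans oxidative O-arylation attaches the meta-substituted D ring, which cannot undergo SNAr, at room temperature, so the aldehyde and the polymerisable styrene survive.

**Step 3**
Reactants: 3 (aryl bromide); 6 (styrene)
Product: 7, 4-{3-[(E)-2-(3-(4-formylphenoxy)-4-methoxyphenyl)ethenyl]phenoxy}-2,3-dimethoxybenzaldehyde (open B–O–A–CH=CH–D–O–C chain, a dialdehyde)
Conditions: Pd(OAc)2 (5 mol %), P(o-tol)3 (15 mol %), Et3N, DMF, 100 °C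
Reagents that add atoms: none (3 and 6 combine with loss of HBr)
Why: In this Mizoroki–Heck reaction only ring A carries Br and only ring D carries vinyl, so one regiochemical assembly is possible, the aldehydes are spectators, and β-insertion with syn β-H elimination gives the E-alkene, which is erased in step 4.

**Step 4**
Reactants: 7
Product: 8, 4-{3-[2-(3-(4-formylphenoxy)-4-methoxyphenyl)ethyl]phenoxy}-2,3-dimethoxybenzaldehyde (saturated A–D bridge, both CHO retained)
Conditions: H2 (1 atm), 10% Pd/C, Ph2S (cat.), EtOAc, rt
Reagents that add atoms: none (hydrogen only)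
Why: Sulfide-poisoned Pd/C chemoselectively saturates the stilbene C=C but is too deactivated to reduce aryl aldehydes, and removing the rigid E-alkene gives the flexible tether needed for ring closure.

**Step 5**
Reactants: 8
Product: 9, macrocyclic (Z)-stilbene trimethyl ether (20-membered ring; new CH=CH between rings B and C)
Conditions: TiCl4, Zn, pyridine, THF, reflux; syringe-pump addition of 8 (about 1 mM final)
Reagents that add atoms: none (two oxygens are lost)
Why: Intramolecular McMurry coupling under pseudo-high dilution joins the only two carbonyls, the aryl ethers are inert to low-valent Ti, the ring should tolerate only the cis alkene across the para,para′ bridge, and the geometry is erased in step 6.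

**Step 6**
Reactants: 9
Product: 10, tri-O-methylneomarchantin B (both bridges CH2CH2)
Conditions: H2 (1 atm), 10% Pd/C, EtOAc/MeOH, rt
Reagents that add atoms: none (hydrogen only)
Why: Catalytic hydrogenation saturates the strained cis-stilbene, no other reducible group remains, and no stereocentre is formed.

**Step 7**
Reactants: 10
Product: 11, neomarchantin B
Conditions: BBr3 (excess), CH2Cl2, −78 °C → rt; ice/H2O work-up under N2
Reagents that add atoms: none (three CH3 groups are replaced by H on hydrolysis)
Why: Lewis-acid aryl methyl ether cleavage by BBr3 removes all three O-methyl groups by bromide attack at CH3, whereas the diaryl ethers have no sp3 C–O bond to cleave and survive.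

## Compound list
1 | 5-bromo-2-methoxyphenol | COc1ccc(Br)cc1O | starting material
2 | 4-fluorobenzaldehyde | O=Cc1ccc(F)cc1 | starting material
3 | 4-(5-bromo-2-methoxyphenoxy)benzaldehyde | COc1ccc(Br)cc1Oc1ccc(C=O)cc1 | intermediate
4 | 4-hydroxy-2,3-dimethoxybenzaldehyde | COc1c(O)ccc(C=O)c1OC | starting material
5 | 3-vinylphenylboronic acid | C=Cc1cccc(B(O)O)c1 | starting material
6 | 2,3-dimethoxy-4-(3-vinylphenoxy)benzaldehyde | C=Cc1cccc(Oc2ccc(C=O)c(OC)c2OC)c1 | intermediate
7 | (E)-stilbene dialdehyde | COc1ccc(/C=C/c2cccc(Oc3ccc(C=O)c(OC)c3OC)c2)cc1Oc1ccc(C=O)cc1 | intermediate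
8 | bibenzyl dialdehyde | COc1ccc(CCc2cccc(Oc3ccc(C=O)c(OC)c3OC)c2)cc1Oc1ccc(C=O)cc1 | intermediate
9 | macrocyclic (Z)-stilbene trimethyl ether | COc1ccc2cc1Oc1ccc(cc1)/C=C\c1ccc(c(OC)c1OC)Oc1cccc(c1)CC2 | intermediate
10 | tri-O-methylneomarchantin B | COc1ccc2cc1Oc1ccc(cc1)CCc1ccc(c(OC)c1OC)Oc1cccc(c1)CC2 | intermediate
11 | neomarchantin B (achiral, C28H24O5) | Oc1ccc2cc1Oc1ccc(cc1)CCc1ccc(c(O)c1O)Oc1cccc(c1)CC2 | target

## Summary
**Total steps:** 7
**Longest linear sequence:** 6 (step 1 or step 2, then steps 3–7)

**Steps most likely to fail**
1. **Step 5, McMurry macrocyclisation.** The risks are oligomers, arrest at the pinacol, and the need for a cis alkene. Fallback: reduce 8 to the diol with NaBH4 and convert it to the bis(benzyl bromide) with PBr3. Then close the ring by intramolecular Wurtz-type coupling (Na, tetraphenylethene, THF, high dilution). This gives 10 directly and makes step 6 unnecessary.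
2. **Step 2, Chan–Lam coupling.** The phenol is electron-poor and ortho-substituted. Fallback: reverse the ether polarity and swap the roles of the two bridges.
   - Couple 1,4-dibromo-2,3-dimethoxybenzene once with 3-hydroxybenzaldehyde (Ullmann mono-etherification).
   - Join the remaining C-ring bromide by Heck reaction to 4-methoxy-3-(4-vinylphenoxy)benzaldehyde, made from isovanillin and 4-vinylphenylboronic acid.
   - Hydrogenate, then close the A–D bridge by McMurry coupling. The step count is unchanged.
3. **Step 4, alkene reduction beside two aryl aldehydes.** Fallback: never form the alkene. Mask 6 as its dimethyl acetal and hydroborate the vinyl group with 9-BBN. Then run a B-alkyl Suzuki–Miyaura coupling with bromide 3 (PdCl2(dppf), K3PO4, DMF/H2O). Acid work-up gives 8 directly.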